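**Plan**

- Retrosynthesis: the diene terminus is cut at C14=C15 (Wittig) and at C14 (allylic oxidation of a prenyl group). Ring B is then cut at C6–C7 and C8–C9, which excises the alkyne C7≡C8 from a cyclobutanone. Next come C9–C11 (enolate prenylation) and C5–C6 / C9–C10 ([2+2] on 1,3,3-trimethylcyclohexene).
- Enabling feature: C6 and C9 of ring B are joined through the ring-fusion bond C5–C10, so ring B without C7=C8 is a cyclobutanone (C5, C6, C9, C10) fused to ring A. Its carbonyl becomes the C6 oxygen, the inserted alkyne becomes C7=C8, and the alkyne's ester becomes the C17 carboxyl.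
- Forward order: ring A (from 3-methylcyclohexenone), then the cis-fused cyclobutane by enantioselective allenoate [2+2], the cyclobutanone, C9 prenylation, and ring B by strain-releasing nickel-catalysed insertion of methyl propiolate. C5 epimerisation, C6 reduction, ester hydrolysis, acetylation, side-chain oxidation and methylenation follow.
- Stereochemistry: C10 (and C5, at first cis) come from the catalyst-controlled suprafacial [2+2]. C9 comes from convex-face alkylation and is carried with retention through the insertion. C5 is corrected to trans by α'-epimerisation, C6 is set by hydride attack anti to the two syn-axial methyls, and 12E by the E-selective SeO2 oxidation.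

Key step: step 6

Remark: carbons are numbered as in labdane (ring A = C1–C5, C10; ring B = C5–C10); the target is (5R,6S,9S,10S,12E)-6-acetoxylabda-7,12,14-trien-17-oic acid.
Assumption: the sense of induction of the oxazaborolidine in step 3 is assigned by analogy with simpler alkenes; the (R)-catalyst would be used if the (1R,6R) adduct predominated.

**Step 1**
Reactants: 1 3-methylcyclohex-2-en-1-one
Product: 2 1,3,3-trimethylcyclohex-1-ene
Conditions: Me2Zn (2.2 equiv), TiCl4 (2.2 equiv), CH2Cl2, −40 °C (forms Me2TiCl2); then 1, −40 → 0 °C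
Reagents that add atoms: dimethylzinc C[Zn]C; dimethyltitanium dichloride (formed in the flask) C[Ti](C)(Cl)Cl
Why: Geminal dimethylation of a ketone with Me2TiCl2: 1,2-methyl addition, ionisation of the tertiary allylic titanium alkoxide to the symmetrical 1,3-dimethylcyclohexenyl cation, and a second methyl transfer, which gives the same alkene at either terminus.

**Step 2**
Reactants: 3 but-3-ynoic acid; 4 2,2,2-trifluoroethanol
Product: 6 2,2,2-trifluoroethyl buta-2,3-dienoate, via trifluoroethyl but-3-ynoate 5 (not isolated)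
Conditions: DCC (1.1 equiv), DMAP (0.1 equiv), CH2Cl2, 0 → 23 °C
Reagents that add atoms: none
Why: Steglich esterification; the but-3-ynoate should isomerise in the flask under DMAP to the conjugated allenoate (propargyl–allenyl prototropy).

**Step 3**
Reactants: 2 1,3,3-trimethylcyclohex-1-ene; 6 2,2,2-trifluoroethyl buta-2,3-dienoate
Product: 7 2,2,2-trifluoroethyl 2-[(1S,6S)-1,5,5-trimethylbicyclo[4.2.0]octan-7-ylidene]acetate (E/Z mixture)
Conditions: (S)-3,3-diphenyl-1-(o-tolyl)tetrahydro-1H,3H-pyrrolo[1,2-c][1,3,2]oxazaborole (20 mol%), AlBr3 (16 mol%), 2 (3 equiv), CH2Cl2, −20 °C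
Reagents that add atoms: none
Why: Catalytic enantioselective Lewis-acid allenoate–alkene [2+2] cycloaddition: the allenoate β-carbon bonds to the less substituted alkene carbon (C5) and the CH2 terminus to C10, where positive charge builds; suprafacial addition gives the cis ring fusion, and the catalyst's face selection sets C5 and C10.

**Step 4**
Reactants: 7 2,2,2-trifluoroethyl 2-[(1S,6S)-1,5,5-trimethylbicyclo[4.2.0]octan-7-ylidene]acetate
Product: 8 (1S,6S)-1,5,5-trimethylbicyclo[4.2.0]octan-7-one
Conditions: O3, CH2Cl2/MeOH (4:1), −78 °C; then Me2S, −78 → 23 °C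
Reagents that add atoms: ozone O=[O+][O-]
Why: Ozonolysis of the only alkene, with reductive work-up, unmasks the cyclobutanone; no stereocentre is touched.

**Step 5**
Reactants: 8 (1S,6S)-1,5,5-trimethylbicyclo[4.2.0]octan-7-one; 9 1-bromo-3-methylbut-2-ene
Product: 11 (1S,6S,8S)-1,5,5-trimethyl-8-(3-methylbut-2-en-1-yl)bicyclo[4.2.0]octan-7-one, via lithium enolate 10 (not isolated)
Conditions: LDA (1.05 equiv), THF, −78 °C; then 9 (1.2 equiv), DMPU, −78 → −30 °C
Reagents that add atoms: none
Why: Kinetic enolisation should occur at the CH2 (C9) and not at the ring-fusion methine; enolate alkylation on the convex face, syn to the angular methyl and away from ring A, sets C9.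

**Step 6**
Reactants: 11 (1S,6S,8S)-1,5,5-trimethyl-8-(3-methylbut-2-en-1-yl)bicyclo[4.2.0]octan-7-one; 12 methyl propiolate
Product: 13 methyl (5S,9S,10S)-6-oxo-15-norlabda-7,12-dien-17-oate (cis-fused)
Conditions: Ni(cod)2 (10 mol%), 1,3-bis(2,6-diisopropylphenyl)imidazol-2-ylidene (12 mol%, premixed), toluene, 80 °C; 12 (3 equiv) added by syringe pump over 8 h
Reagents that add atoms: none
Why: Proposed new method: zerovalent nickel couples the strained C6 carbonyl and the alkyne by oxidative cyclisation (C6–C7 bond; the ester-bearing carbon goes to nickel as a nickel enolate and the unsubstituted carbon meets C6, as in nickel-catalysed ynoate–aldehyde reductive couplings), strain release then drives β-carbon elimination of the C6–C9 bond, and C(sp2)–C(sp3) reductive elimination forms C8–C9. The closest known reaction type is the nickel-catalysed intermolecular insertion of internal alkynes into 3-substituted cyclobutanones; a terminal ynoate and an α,α'-disubstituted ring-fused cyclobutanone lie outside it. Ring B is closed as a formal [4+2] ring expansion of the four-membered ring (acyl–alkyl unit C6–C5–C10–C9 plus C7≡C8) through a seven-membered nickelacycle. No new stereocentre is formed: C9 should migrate with retention in both organometallic steps, and C5 and C10 are not involved. The step needs site selectivity (C6–C9 over C6–C5), which the position of C5 between two quaternary carbons (C4 and C10) should secure; alkyne regioselectivity, which the ester should secure; and chemoselectivity over alkyne cyclotrimerisation, addressed by slow addition of 12 to a carbene-ligated catalyst that carries no free nucleophilic phosphine.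

**Step 7**
Reactants: 13 methyl (5S,9S,10S)-6-oxo-15-norlabda-7,12-dien-17-oate
Product: 14 methyl (5R,9S,10S)-6-oxo-15-norlabda-7,12-dien-17-oate (trans-fused)
Conditions: K2CO3 (0.5 equiv), MeOH, 0 → 23 °C
Reagents that add atoms: none
Why: Base-mediated epimerisation through the cross-conjugated C5 (α') enolate should give the more stable trans-decalin by reprotonation anti to the angular methyl; exchange of the γ-hydrogen at C9 is expected to be much slower.

**Step 8**
Reactants: 14 methyl (5R,9S,10S)-6-oxo-15-norlabda-7,12-dien-17-oate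
Product: 15 methyl (5R,6S,9S,10S)-6-hydroxy-15-norlabda-7,12-dien-17-oate
Conditions: NaBH4, CeCl3·7H2O, MeOH, −40 °C
Reagents that add atoms: none
Why: Luche 1,2-reduction; hydride should attack C6 from the face opposite the two syn-axial methyls (C20 and the axial C4 methyl), giving the axial alcohol syn to C20.

**Step 9**
Reactants: 15 methyl (5R,6S,9S,10S)-6-hydroxy-15-norlabda-7,12-dien-17-oate
Product: 16 (5R,6S,9S,10S)-6-hydroxy-15-norlabda-7,12-dien-17-oic acid
Conditions: LiOH·H2O, THF/MeOH/H2O (3:1:1), 45 °C; then 1 M HCl to pH 3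
Reagents that add atoms: lithium hydroxide [Li+].[OH-]
Why: Saponification of the methyl ester; the C6 oxygen and the C8 carboxyl are trans across C7=C8, so no lactone can form, and the C9 hydrogen is not acidic in this cross-conjugated position.

**Step 10**
Reactants: 16 (5R,6S,9S,10S)-6-hydroxy-15-norlabda-7,12-dien-17-oic acid
Product: 18 (5R,6S,9S,10S)-6-acetoxy-15-norlabda-7,12-dien-17-oic acid, via mixed anhydride 17 (not isolated)
Conditions: Ac2O, pyridine, DMAP (0.2 equiv), 40 °C; then H2O/THF, NaHCO3, 23 °C; acidify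
Reagents that add atoms: acetic anhydride CC(=O)OC(C)=O
Why: DMAP-catalysed acetylation of the hindered axial alcohol; the mixed carboxylic–acetic anhydride formed alongside is hydrolysed in the aqueous work-up.

**Step 11**
Reactants: 18 (5R,6S,9S,10S)-6-acetoxy-15-norlabda-7,12-dien-17-oic acid
Product: 20 (5R,6S,9S,10S,12E)-6-acetoxy-14-oxo-15-norlabda-7,12-dien-17-oic acid, via allylic alcohol 19 (not isolated)
Conditions: SeO2 (1.5 equiv), 1,4-dioxane, 80 °C
Reagents that add atoms: selenium dioxide O=[Se]=O
Why: Riley allylic oxidation (ene reaction, then [2,3]-sigmatropic shift) should occur at the E-methyl of the gem-dimethyl alkene and continue to the (E)-enal; the electron-poor C7=C8 alkene is inert to it.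

**Step 12**
Reactants: 20 (5R,6S,9S,10S,12E)-6-acetoxy-14-oxo-15-norlabda-7,12-dien-17-oic acid
Product: 21 (5R,6S,9S,10S,12E)-6-acetoxylabda-7,12,14-trien-17-oic acid
Conditions: Ph3PCH3Br (3.2 equiv), KOtBu (3.0 equiv), THF, 0 °C; then 20, −78 → 0 °C; aqueous citric acid work-up
Reagents that add atoms: methyltriphenylphosphonium bromide C[P+](c1ccccc1)(c1ccccc1)c1ccccc1.[Br-]
Why: Wittig methylenation; the non-stabilised ylide should react with the enal far faster than with the hindered acetate or the carboxylate (which takes up one equivalent of ylide), and the C12=C13 geometry is not touched.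

**Compound list**

1 | 3-methylcyclohex-2-en-1-one | CC1=CC(=O)CCC1 | starting material
2 | 1,3,3-trimethylcyclohex-1-ene | CC1=CC(C)(C)CCC1 | intermediate
3 | but-3-ynoic acid | C#CCC(=O)O | starting material
4 | 2,2,2-trifluoroethanol | OCC(F)(F)F | starting material
5 | 2,2,2-trifluoroethyl but-3-ynoate (not isolated) | C#CCC(=O)OCC(F)(F)F | intermediate
6 | 2,2,2-trifluoroethyl buta-2,3-dienoate | C=C=CC(=O)OCC(F)(F)F | intermediate
7 | 2,2,2-trifluoroethyl 2-[(1S,6S)-1,5,5-trimethylbicyclo[4.2.0]octan-7-ylidene]acetate (cis-fused, E/Z mixture) | C1C(=CC(=O)OCC(F)(F)F)[C@H]2C(C)(C)CCC[C@@]12C | intermediate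
8 | (1S,6S)-1,5,5-trimethylbicyclo[4.2.0]octan-7-one (cis-fused) | C1C(=O)[C@H]2C(C)(C)CCC[C@@]12C | intermediate
9 | 1-bromo-3-methylbut-2-ene (prenyl bromide) | CC(C)=CCBr | starting material
10 | lithium enolate of 8 (not isolated) | C1=C([O-])[C@H]2C(C)(C)CCC[C@@]12C.[Li+] | intermediate
11 | (1S,6S,8S)-1,5,5-trimethyl-8-(3-methylbut-2-en-1-yl)bicyclo[4.2.0]octan-7-one (prenyl syn to the angular methyl) | CC(C)=CC[C@@H]1C(=O)[C@H]2C(C)(C)CCC[C@@]12C | intermediate
12 | methyl propiolate | C#CC(=O)OC | starting material
13 | methyl (5S,9S,10S)-6-oxo-15-norlabda-7,12-dien-17-oate (cis-fused; H-5 syn to CH3-20) | CC(C)=CC[C@@H]1C(C(=O)OC)=CC(=O)[C@H]2C(C)(C)CCC[C@@]12C | intermediate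
14 | methyl (5R,9S,10S)-6-oxo-15-norlabda-7,12-dien-17-oate (trans-fused) | CC(C)=CC[C@@H]1C(C(=O)OC)=CC(=O)[C@@H]2C(C)(C)CCC[C@@]12C | intermediate
15 | methyl (5R,6S,9S,10S)-6-hydroxy-15-norlabda-7,12-dien-17-oate (6-OH syn to CH3-20) | CC(C)=CC[C@@H]1C(C(=O)OC)=C[C@H](O)[C@@H]2C(C)(C)CCC[C@@]12C | intermediate
16 | (5R,6S,9S,10S)-6-hydroxy-15-norlabda-7,12-dien-17-oic acid | CC(C)=CC[C@@H]1C(C(=O)O)=C[C@H](O)[C@@H]2C(C)(C)CCC[C@@]12C | intermediate
17 | acetic (5R,6S,9S,10S)-6-acetoxy-15-norlabda-7,12-dien-17-oic anhydride (not isolated) | CC(C)=CC[C@@H]1C(C(=O)OC(C)=O)=C[C@H](OC(C)=O)[C@@H]2C(C)(C)CCC[C@@]12C | intermediate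
18 | (5R,6S,9S,10S)-6-acetoxy-15-norlabda-7,12-dien-17-oic acid | CC(C)=CC[C@@H]1C(C(=O)O)=C[C@H](OC(C)=O)[C@@H]2C(C)(C)CCC[C@@]12C | intermediate
19 | (5R,6S,9S,10S,12E)-6-acetoxy-14-hydroxy-15-norlabda-7,12-dien-17-oic acid (not isolated) | OC/C(C)=C/C[C@@H]1C(C(=O)O)=C[C@H](OC(C)=O)[C@@H]2C(C)(C)CCC[C@@]12C | intermediate
20 | (5R,6S,9S,10S,12E)-6-acetoxy-14-oxo-15-norlabda-7,12-dien-17-oic acid | O=C/C(C)=C/C[C@@H]1C(C(=O)O)=C[C@H](OC(C)=O)[C@@H]2C(C)(C)CCC[C@@]12C | intermediate
21 | (5R,6S,9S,10S,12E)-6-acetoxylabda-7,12,14-trien-17-oic acid | C=C/C(C)=C/C[C@@H]1C(C(=O)O)=C[C@H](OC(C)=O)[C@@H]2C(C)(C)CCC[C@@]12C | target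

**Step count**

Total: 12 steps. Longest linear sequence: 11 steps (steps 1 and 3–12, from 1).

**Steps most likely to fail, with fallbacks**

Step 6 (labelled step). Alkyne cyclotrimerisation may outrun the insertion, β-carbon elimination may occur on the C5 side, or the alkylnickel intermediate may undergo β-hydride elimination. The fallback uses known chemistry, sets out from 8 and returns at 14; it forms C8–C9 and C6–C7 in separate operations.
- Cyclobutanone 8 is C-acetylated at C9 (LiHMDS, THF, −78 °C; 1-acetylimidazole) to the 2-acetylcyclobutanone F1.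
- F1 is C-prenylated as its enolate (K2CO3, 9, acetone) to the quaternary β-diketone F2.
- NaOMe in MeOH opens the strained ring by retro-Claisen cleavage of C6–C9 to the δ-keto ester F3.
- KOtBu in THF closes ring B by Claisen (Dieckmann-type) condensation of the methyl ketone onto the ester, giving the cyclohexane-1,3-dione F4. In F4 both C5 and C9 are α to a carbonyl and should settle to the trans-fused, equatorial arrangement.
- Tf2O/2,6-lutidine should give the vinylogous triflate F5 at the less hindered C8 oxygen.
- Methoxycarbonylation (Pd(OAc)2, dppp, CO, MeOH, Et3N) gives 14.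

Step 3. The hindered trisubstituted alkene may react sluggishly, an ene pathway may compete, or enantiofacial selectivity may be poor. The fallback sets out from 2 and returns at 8.
- Dichloroketene (Cl3CCOCl, Zn–Cu couple, Et2O) adds in a substrate-controlled [2+2] with the same regiochemistry to give the racemic dichlorocyclobutanone F6.
- Zn/AcOH dechlorinates F6 to the racemic cyclobutanone F7.
- Preparative chromatography on a chiral stationary phase separates the (1S,6S) enantiomer, which is 8.

Step 7. Competing γ-deprotonation may scramble C9 or move the double bond to C8=C9 during equilibration. The fallback sets out from 13 and returns at 14; it replaces reversible equilibration by irreversible kinetic enolisation and face-selective protonation.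
- LiHMDS with TMSCl present (THF, −78 °C) traps the kinetic C5 (α') enolate as the cross-conjugated silyl dienol ether F8.
- Protonolysis (HCl in MeOH/THF, −40 °C) should deliver the proton to C5 anti to the angular methyl, giving 14.

**Further compounds**

F1 | step 6 | (1R,6S)-8-acetyl-1,5,5-trimethylbicyclo[4.2.0]octan-7-one (C8 epimers/enol) | CC(=O)C1C(=O)[C@H]2C(C)(C)CCC[C@@]12C
F2 | step 6 | (1R,6S)-8-acetyl-1,5,5-trimethyl-8-(3-methylbut-2-en-1-yl)bicyclo[4.2.0]octan-7-one | CC(=O)C1(CC=C(C)C)C(=O)[C@H]2C(C)(C)CCC[C@@]12C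
F3 | step 6 | methyl (1S,2S)-2,6,6-trimethyl-2-(6-methyl-2-oxohept-5-en-3-yl)cyclohexane-1-carboxylate (side-chain epimers) | COC(=O)[C@H]1C(C)(C)CCC[C@@]1(C)C(CC=C(C)C)C(C)=O
F4 | step 6 | (5R,9S,10S)-15,17-dinorlabd-12-ene-6,8-dione | CC(C)=CC[C@@H]1C(=O)CC(=O)[C@@H]2C(C)(C)CCC[C@@]12C
F5 | step 6 | (5R,9S,10S)-6-oxo-15,17-dinorlabda-7,12-dien-8-yl trifluoromethanesulfonate | CC(C)=CC[C@@H]1C(OS(=O)(=O)C(F)(F)F)=CC(=O)[C@@H]2C(C)(C)CCC[C@@]12C
F6 | step 3 | racemic cis-fused 8,8-dichloro-1,5,5-trimethylbicyclo[4.2.0]octan-7-one | ClC1(Cl)C(=O)[C@H]2C(C)(C)CCC[C@@]12C.ClC1(Cl)C(=O)[C@@H]2C(C)(C)CCC[C@]12C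
F7 | step 3 | racemic cis-fused 1,5,5-trimethylbicyclo[4.2.0]octan-7-one | C1C(=O)[C@H]2C(C)(C)CCC[C@@]12C.C1C(=O)[C@@H]2C(C)(C)CCC[C@]12C
F8 | step 7 | methyl (9S,10S)-6-(trimethylsilyloxy)-15-norlabda-5,7,12-trien-17-oate | CC(C)=CC[C@@H]1C(C(=O)OC)=CC(O[Si](C)(C)C)=C2C(C)(C)CCC[C@@]12C
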